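**Strategy.** The C3 acetate is treated as a masked C-acetyl group (Baeyer–Villiger, retention), so that C2 with its methyl, C3 and both acetate carbons of the piperidine map onto pentane-2,4-dione. Everything rests on annulating this symmetric diketone onto an (S)-3-azido-1-bromoalkane that carries C4–C6, the ring nitrogen and the ketal-masked side chain. In one pot, Staudinger/aza-Wittig condensation joins N1 to C2 and base-mediated C-alkylation of the resulting enaminone joins C3 to C4, closing the six-membered ring as a cyclic vinylogous amide. The C6 stereocentre then steers a syn hydrogenation to the all-cis piperidine.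

Key step: step 5

Assumption: (S)-2-(2-bromoethyl)oxirane is bought as an enantiopure building block.

**Step 1**
Reactants: 1 12-bromododecanoic acid
Product: 2 13-bromotridecan-2-one
Conditions: MeLi (2.2 equiv), THF, −78 → 0 °C; inverse quench into cold 1 M HCl
Reagents that add atoms: methyllithium, [Li]C
Why: Carboxylic acid to methyl ketone with an organolithium: the lithium carboxylate takes up a second MeLi to give a gem-dilithio diolate that collapses to the ketone only on acidic quench, and the primary bromide should be inert to MeLi at low temperature.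

**Step 2**
Reactants: 2 13-bromotridecan-2-one
Product: 3 2-(11-bromoundecyl)-2-methyl-1,3-dioxolane
Conditions: ethylene glycol, TsOH·H2O (cat.), toluene, reflux, Dean–Stark
Reagents that add atoms: ethylene glycol, OCCO
Why: Acid-catalysed ketalisation with azeotropic removal of water masks the side-chain ketone against the Grignard, base, hydrogenation and peracid steps that follow.

**Step 3**
Reactants: 3 2-(11-bromoundecyl)-2-methyl-1,3-dioxolane; 4 (S)-2-(2-bromoethyl)oxirane
Product: 6 (3R)-1-bromo-15-(2-methyl-1,3-dioxolan-2-yl)pentadecan-3-ol, via alkylmagnesium bromide 5 (not isolated)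
Conditions: Mg, THF, 40 °C; then CuI (10 mol %), 4, THF, −40 → −20 °C; H2O
Reagents that add atoms: none
Why: Copper-catalysed Grignard opening of a terminal epoxide occurs at the unsubstituted CH2 with retention at the carbinol carbon and at −40 °C should outpace coupling at the primary bromide; the stereocentre is taken from 4.

**Step 4**
Reactants: 6 (3R)-1-bromo-15-(2-methyl-1,3-dioxolan-2-yl)pentadecan-3-ol
Product: 7 2-[(13S)-13-azido-15-bromopentadecyl]-2-methyl-1,3-dioxolane
Conditions: PPh3, DIAD, (PhO)2P(O)N3, THF, 0 °C → rt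
Reagents that add atoms: diphenylphosphoryl azide, [N-]=[N+]=NP(=O)(Oc1ccccc1)Oc1ccccc1
Why: Mitsunobu azidation displaces the oxyphosphonium by azide in an SN2 process, which inverts the carbinol centre to the S configuration required at C6 and leaves the primary bromide untouched.

**Step 5**
Reactants: 7 2-[(13S)-13-azido-15-bromopentadecyl]-2-methyl-1,3-dioxolane; 8 pentane-2,4-dione
Product: 11 1-{(6S)-2-methyl-6-[12-(2-methyl-1,3-dioxolan-2-yl)dodecyl]-1,4,5,6-tetrahydropyridin-3-yl}ethan-1-one, via iminophosphorane 9 (not isolated), via open-chain enaminone 10 (not isolated)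
Conditions: PPh3 (1.05 equiv), 8 (1.05 equiv), THF, rt → 50 °C; then NaH, THF–DMF, 0 → 40 °C (one pot)
Reagents that add atoms: none
Why: Staudinger reaction of azide 7 with PPh3 gives iminophosphorane 9, which condenses with one carbonyl of the symmetric diketone 8 (aza-Wittig type, Ph3P=O lost) to the Z-enaminone 10 and so forms the N1–C2 bond; NaH then deprotonates the N–H and the α-carbon of the aza-enolate displaces the primary bromide, forming C3–C4. The closest known reaction type is the annulation of 3-halopropylamines onto 1,3-dicarbonyl compounds to give cyclic β-enaminones, here run from the azide so that no free haloamine accumulates. The ring closes as a 6-exo-tet C-alkylation in which the enaminone C=C lies inside the new ring (6-enolendo-exo-tet). No new stereocentre is created, and the C6 centre, which carries no acidic hydrogen, passes through unchanged. The step needs C-alkylation to beat N- and O-alkylation, which ring size secures (N-attack would give an azetidine, O-attack an eight-membered ring), and the condensation needs no regiocontrol because both carbonyls of 8 are equivalent. The second acetyl group stays on C3 as the latent acetate.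

**Step 6**
Reactants: 11 1-{(6S)-2-methyl-6-[12-(2-methyl-1,3-dioxolan-2-yl)dodecyl]-1,4,5,6-tetrahydropyridin-3-yl}ethan-1-one
Product: 12 1-{(2R,3R,6S)-2-methyl-6-[12-(2-methyl-1,3-dioxolan-2-yl)dodecyl]piperidin-3-yl}ethan-1-one
Conditions: H2 (4 atm), PtO2 (10 mol %), EtOH–AcOH (20:1), rt; aq. NaHCO3
Reagents that add atoms: none
Why: Heterogeneous syn hydrogenation of the acid-activated vinylogous amide should deliver both hydrogens to the C2=C3 face anti to the C6 side chain, which sets C2 and C3 cis to each other and to C6 (all-cis, 2R,3R,6S).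

**Step 7**
Reactants: 12 1-{(2R,3R,6S)-2-methyl-6-[12-(2-methyl-1,3-dioxolan-2-yl)dodecyl]piperidin-3-yl}ethan-1-one
Product: 13 tert-butyl (2R,3R,6S)-3-acetyl-2-methyl-6-[12-(2-methyl-1,3-dioxolan-2-yl)dodecyl]piperidine-1-carboxylate
Conditions: Boc2O (3 equiv), NaHCO3, THF–H2O, 40 °C
Reagents that add atoms: di-tert-butyl dicarbonate, CC(C)(C)OC(=O)OC(=O)OC(C)(C)C
Why: Carbamate formation (N-Boc protection) shields the secondary amine from N-oxidation by peracid and blocks retro-Michael epimerisation of the β-amino ketone.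

**Step 8**
Reactants: 13 tert-butyl (2R,3R,6S)-3-acetyl-2-methyl-6-[12-(2-methyl-1,3-dioxolan-2-yl)dodecyl]piperidine-1-carboxylate
Product: 14 tert-butyl (2R,3R,6S)-3-acetoxy-2-methyl-6-[12-(2-methyl-1,3-dioxolan-2-yl)dodecyl]piperidine-1-carboxylate
Conditions: mCPBA (4 equiv), Na2HPO4, CH2Cl2, rt, dark
Reagents that add atoms: mCPBA, OOC(=O)c1cccc(Cl)c1
Why: Baeyer–Villiger oxidation, in which the secondary ring carbon C3 migrates in preference to methyl with retention of configuration, turns C3–acetyl into C3–OAc while the ketal keeps the side-chain ketone out of reach.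

**Step 9**
Reactants: 14 tert-butyl (2R,3R,6S)-3-acetoxy-2-methyl-6-[12-(2-methyl-1,3-dioxolan-2-yl)dodecyl]piperidine-1-carboxylate
Product: 15 (−)-3-O-acetylspectaline, (2R,3R,6S)-2-methyl-6-(13-oxotetradecyl)piperidin-3-yl acetate
Conditions: TFA–CH2Cl2–H2O (10:10:1), 0 °C → rt; cold aq. NaHCO3
Reagents that add atoms: water, O
Why: Acidolysis removes the Boc group and aqueous acid hydrolyses the dioxolane in the same pot (carbamate cleavage and ketal hydrolysis), the secondary acetate being stable to TFA; a cold, brief bicarbonate work-up should limit O-to-N acetyl transfer.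

**Compound list**
1 | 12-bromododecanoic acid | OC(=O)CCCCCCCCCCCBr | starting material
2 | 13-bromotridecan-2-one | CC(=O)CCCCCCCCCCCBr | intermediate
3 | 2-(11-bromoundecyl)-2-methyl-1,3-dioxolane | CC1(CCCCCCCCCCCBr)OCCO1 | intermediate
4 | (S)-2-(2-bromoethyl)oxirane | BrCC[C@H]1CO1 | starting material
5 | [11-(2-methyl-1,3-dioxolan-2-yl)undecyl]magnesium bromide (not isolated) | CC1(CCCCCCCCCCC[Mg]Br)OCCO1 | intermediate
6 | (3R)-1-bromo-15-(2-methyl-1,3-dioxolan-2-yl)pentadecan-3-ol | CC1(CCCCCCCCCCCC[C@@H](O)CCBr)OCCO1 | intermediate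
7 | 2-[(13S)-13-azido-15-bromopentadecyl]-2-methyl-1,3-dioxolane | CC1(CCCCCCCCCCCC[C@H](N=[N+]=[N-])CCBr)OCCO1 | intermediate
8 | pentane-2,4-dione | CC(=O)CC(C)=O | starting material
9 | 2-[(13S)-15-bromo-13-[(triphenylphosphoranylidene)amino]pentadecyl]-2-methyl-1,3-dioxolane (not isolated) | CC1(CCCCCCCCCCCC[C@H](N=P(c2ccccc2)(c2ccccc2)c2ccccc2)CCBr)OCCO1 | intermediate
10 | (3Z)-4-{[(3S)-1-bromo-15-(2-methyl-1,3-dioxolan-2-yl)pentadecan-3-yl]amino}pent-3-en-2-one (not isolated) | CC1(CCCCCCCCCCCC[C@H](N/C(C)=C\C(C)=O)CCBr)OCCO1 | intermediate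
11 | 1-{(6S)-2-methyl-6-[12-(2-methyl-1,3-dioxolan-2-yl)dodecyl]-1,4,5,6-tetrahydropyridin-3-yl}ethan-1-one | CC1(CCCCCCCCCCCC[C@H]2CCC(C(C)=O)=C(C)N2)OCCO1 | intermediate
12 | 1-{(2R,3R,6S)-2-methyl-6-[12-(2-methyl-1,3-dioxolan-2-yl)dodecyl]piperidin-3-yl}ethan-1-one | CC1(CCCCCCCCCCCC[C@H]2CC[C@@H](C(C)=O)[C@@H](C)N2)OCCO1 | intermediate
13 | tert-butyl (2R,3R,6S)-3-acetyl-2-methyl-6-[12-(2-methyl-1,3-dioxolan-2-yl)dodecyl]piperidine-1-carboxylate | CC1(CCCCCCCCCCCC[C@H]2CC[C@@H](C(C)=O)[C@@H](C)N2C(=O)OC(C)(C)C)OCCO1 | intermediate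
14 | tert-butyl (2R,3R,6S)-3-acetoxy-2-methyl-6-[12-(2-methyl-1,3-dioxolan-2-yl)dodecyl]piperidine-1-carboxylate | CC1(CCCCCCCCCCCC[C@H]2CC[C@@H](OC(C)=O)[C@@H](C)N2C(=O)OC(C)(C)C)OCCO1 | intermediate
15 | (−)-3-O-acetylspectaline, (2R,3R,6S)-2-methyl-6-(13-oxotetradecyl)piperidin-3-yl acetate | CC(=O)CCCCCCCCCCCC[C@H]1CC[C@@H](OC(C)=O)[C@@H](C)N1 | target

**Count.** Total steps: 9. Longest linear sequence: 9 steps (1 → 15).

**Steps most likely to fail**

Step 5. The open-chain enaminone may react between molecules (N- or C-alkylation, oligomers) or lose HBr faster than it cyclises, and the iminophosphorane may be alkylated before it condenses. The fallback sets out from 7 and reverses the order of bond formation. Bromide 7 is used to C-alkylate pentane-2,4-dione 8 (K2CO3, NaI cat., acetone, reflux), and the azido diketone 3-[(3S)-3-azido-15-(2-methyl-1,3-dioxolan-2-yl)pentadecyl]pentane-2,4-dione F1 is isolated. Treatment with PPh3 in toluene at 60 °C then effects Staudinger reduction and intramolecular aza-Wittig closure onto one of the two equivalent ketones. Tautomerisation gives the cyclic enaminone, and the route is rejoined at 11.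

Step 6. Facial selectivity may be incomplete, C3 may epimerise through the iminium/enamine pair in acid, and the acetyl carbonyl may be reduced on platinum. The fallback sets out from 11. The vinylogous amide is N-acylated (Boc2O, DMAP, MeCN) to tert-butyl (2S)-5-acetyl-6-methyl-2-[12-(2-methyl-1,3-dioxolan-2-yl)dodecyl]-3,4-dihydro-2H-pyridine-1-carboxylate F2. Allylic strain against the carbamate should now hold the side chain axial, so neutral hydrogenation (H2, Rh/Al2O3 or Pd/C, EtOAc) should add to the opposite face. This gives 13 directly; step 7 is skipped and the route is rejoined at 13.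

Step 8. Oxygen insertion at the hindered ketone may be slow, and the acid by-product may erode the Boc group or the ketal before conversion is complete. The fallback sets out from 13 and replaces the acyl shift by degradation and reduction.
- Thermodynamic enol silylation (TMSCl, NaI, Et3N, MeCN) should give tert-butyl (2R,6S)-2-methyl-6-[12-(2-methyl-1,3-dioxolan-2-yl)dodecyl]-3-[1-(trimethylsilyloxy)ethylidene]piperidine-1-carboxylate F3.
- Ozonolysis (O3, CH2Cl2, −78 °C; Me2S) should give tert-butyl (2R,6S)-2-methyl-6-[12-(2-methyl-1,3-dioxolan-2-yl)dodecyl]-3-oxopiperidine-1-carboxylate F4.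
- Reduction with LiBH(s-Bu)3 in THF at −78 °C, with hydride arriving anti to the axial C2 methyl, should give tert-butyl (2R,3R,6S)-3-hydroxy-2-methyl-6-[12-(2-methyl-1,3-dioxolan-2-yl)dodecyl]piperidine-1-carboxylate F5.
- Acetylation (Ac2O, DMAP, pyridine) rejoins the route at 14.

**Further compounds**
F1 | step 5 | 3-[(3S)-3-azido-15-(2-methyl-1,3-dioxolan-2-yl)pentadecyl]pentane-2,4-dione | CC1(CCCCCCCCCCCC[C@H](N=[N+]=[N-])CCC(C(C)=O)C(C)=O)OCCO1
F2 | step 6 | tert-butyl (2S)-5-acetyl-6-methyl-2-[12-(2-methyl-1,3-dioxolan-2-yl)dodecyl]-3,4-dihydro-2H-pyridine-1-carboxylate | CC1(CCCCCCCCCCCC[C@H]2CCC(C(C)=O)=C(C)N2C(=O)OC(C)(C)C)OCCO1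
F3 | step 8 | tert-butyl (2R,6S)-2-methyl-6-[12-(2-methyl-1,3-dioxolan-2-yl)dodecyl]-3-[1-(trimethylsilyloxy)ethylidene]piperidine-1-carboxylate | CC1(CCCCCCCCCCCC[C@H]2CCC(=C(C)O[Si](C)(C)C)[C@@H](C)N2C(=O)OC(C)(C)C)OCCO1
F4 | step 8 | tert-butyl (2R,6S)-2-methyl-6-[12-(2-methyl-1,3-dioxolan-2-yl)dodecyl]-3-oxopiperidine-1-carboxylate | CC1(CCCCCCCCCCCC[C@H]2CCC(=O)[C@@H](C)N2C(=O)OC(C)(C)C)OCCO1
F5 | step 8 | tert-butyl (2R,3R,6S)-3-hydroxy-2-methyl-6-[12-(2-methyl-1,3-dioxolan-2-yl)dodecyl]piperidine-1-carboxylate | CC1(CCCCCCCCCCCC[C@H]2CC[C@@H](O)[C@@H](C)N2C(=O)OC(C)(C)C)OCCO1
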